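## Retrosynthetic overview

1. The target is methyl (13S)-2α-acetoxy-3α-hydroxylabd-7-en-15-oate. The 3α-OH comes from β-face hydride reduction of the 2α-acetoxy-3-ketone, and the C2–O bond from acetoxylation of the Δ2 enol silane of the Δ7 3-ketone.
2. The Δ7 alkene comes from regioselective loss of the 8α-OH. The C3 oxygen is the key disconnection: a late-stage P450 C–H hydroxylation (C–O bond) of methyl (13S)-8α-hydroxylabdan-15-oate, then oxidation to the ketone.
3. Side chain: C13 is set by copper hydride 1,4-reduction of the (E)-enoate, which comes from a Horner–Wadsworth–Emmons reaction on the methyl ketone obtained by oxidative cleavage of the vinyl carbinol of sclareol.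
4. Rings: none is formed. Both rings of the trans-decalin, with C5, C9 and C10, are taken intact from (−)-sclareol.

Naming: labdane numbering, normal series throughout (5α-H, 9α-H, 10β-CH3, as in sclareol). Ring A is C1–C5/C10, ring B is C5–C10, the side chain C11–C16 sits on C9.

Assumption: (R)-DTBM-SEGPHOS is written for step 3 on the assumption that it delivers hydride to the Re face of C13 of the (E)-enoate; if a test run gives the 13R epimer, the (S)-ligand is used with nothing else changed.

## Route

Step 1
Reactants: 1 (−)-sclareol [(13R)-labd-14-ene-8α,13-diol]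
Product: 4 8α-hydroxy-14,15-dinorlabdan-13-one, via labdane-8α,13,14,15-tetrol 2 (not isolated), via hydroxy aldehyde 3 (not isolated)
Conditions: OsO4 (1 mol %), NaIO4 (4 equiv), 2,6-lutidine, dioxane/H2O 3:1, rt
Reagents that add atoms: none
Why: Lemieux–Johnson oxidation: OsO4 dihydroxylates the only alkene and NaIO4 cleaves both diol bonds of the 13,14,15-triol unit, so C13 is released as the methyl ketone (its oxygen is the original 13-OH), while the lutidine buffer keeps the δ-hydroxy ketone from dehydrating to the enol ether; no ring stereocentre is touched.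

Step 2
Reactants: 4 8α-hydroxy-14,15-dinorlabdan-13-one; 5 trimethyl phosphonoacetate
Product: 6 methyl (13E)-8α-hydroxylabd-13-en-15-oate
Conditions: NaH (2.8 equiv), 5 (3.0 equiv), THF, 0 → 65 °C; Z isomer removed on silica
Reagents that add atoms: trimethyl phosphonoacetate (compound 5), COC(=O)CP(=O)(OC)OC
Why: Horner–Wadsworth–Emmons olefination of the open-chain ketone gives mainly the E enoate (ester trans to the larger C12 chain, about 4:1), and keeping the phosphonate in excess over NaH leaves the tertiary 8-OH protonated so that no oxa-Michael closure onto the enoate occurs.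

Step 3
Reactants: 6 methyl (13E)-8α-hydroxylabd-13-en-15-oate
Product: 7 methyl (13S)-8α-hydroxylabdan-15-oate
Conditions: Cu(OAc)2·H2O (3 mol %), (R)-DTBM-SEGPHOS (3 mol %), (EtO)2MeSiH, t-BuOH, toluene, 0 °C → rt
Reagents that add atoms: none
Why: Copper hydride-catalysed asymmetric conjugate reduction: the bisphosphine-bound monovalent copper hydride adds to the Re face of C13 under catalyst control (the ring stereocentres are too remote to interfere) and t-BuOH protonates the copper enolate, which sets 13S.

Step 4
Reactants: 7 methyl (13S)-8α-hydroxylabdan-15-oate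
Product: 8 methyl (13S)-3β,8α-dihydroxylabdan-15-oate
Conditions: cytochrome P450 BM3 variant of the lineage evolved for C3 hydroxylation of sclareol (E. coli lysate), NADP+ (cat.), glucose dehydrogenase, D-glucose, air, KPi pH 8.0, 5% DMSO, 25 °C
Reagents that add atoms: dioxygen, O=O
Why: Proposed new method: the tetravalent iron-oxo haem species abstracts the equatorial 3β-hydrogen of ring A (the methylene farthest from the deactivating C8 carbinol and C15 ester, held over the haem by the same decalin/8α-OH recognition as sclareol, with the saturated ester chain in the fatty-acid channel) and oxygen rebound with retention forms the C3–O bond as the 3β-alcohol; the closest known reaction is the C3β hydroxylation of sclareol and sclareolide by this enzyme family, which has not been shown on a labdan-15-oate ester.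

Step 5
Reactants: 8 methyl (13S)-3β,8α-dihydroxylabdan-15-oate
Product: 9 methyl (13S)-8α-hydroxy-3-oxolabdan-15-oate
Conditions: Dess–Martin periodinane, CH2Cl2, rt
Reagents that add atoms: none
Why: Dess–Martin oxidation turns the secondary 3β-alcohol into the ketone; the tertiary 8-OH cannot be oxidised and the ester is inert.

Step 6
Reactants: 9 methyl (13S)-8α-hydroxy-3-oxolabdan-15-oate
Product: 10 methyl (13S)-3-oxolabd-7-en-15-oate
Conditions: PPh3, I2, CH2Cl2, rt
Reagents that add atoms: none
Why: Ph3P/I2 dehydration of a tertiary alcohol (ionisation of the alkoxyphosphonium ion, E1-type proton loss): the C8 cation loses the accessible C7 proton to give the endocyclic trisubstituted Δ7 alkene rather than the exocyclic Δ8(17) or the strained tetrasubstituted Δ8 isomer.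

Step 7
Reactants: 10 methyl (13S)-3-oxolabd-7-en-15-oate
Product: 12 methyl (13S)-2α-acetoxy-3-oxolabd-7-en-15-oate, via silyl enol ether 11 (not isolated)
Conditions: TMSOTf, Et3N, CH2Cl2, 0 °C; pentane, filter; then Pb(OAc)4, CH2Cl2, −20 → 0 °C
Reagents that add atoms: lead tetraacetate, CC(=O)O[Pb](OC(C)=O)(OC(C)=O)OC(C)=O (acetoxy group of 12); trimethylsilyl trifluoromethanesulfonate, C[Si](C)(C)OS(=O)(=O)C(F)(F)F (silyl group of 11 only)
Why: Rubottom-type acetoxylation of an enol silane with tetravalent lead: soft enolisation can only give the Δ2 enol silane because C4 is quaternary and it spares the ester and the Δ7 alkene, and acetate is delivered to C2 from the open α face (the β face is blocked by the axial C10 and C4β methyls), giving the equatorial 2α-acetate, which is also the thermodynamic epimer.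

Step 8
Reactants: 12 methyl (13S)-2α-acetoxy-3-oxolabd-7-en-15-oate
Product: 13 methyl (13S)-2α-acetoxy-3α-hydroxylabd-7-en-15-oate (target; 2R,3S,5R,9S,10R,13S)
Conditions: LiBH(s-Bu)3 (1.2 equiv), THF, −78 °C; AcOH quench at −78 °C
Reagents that add atoms: none
Why: Diastereoselective ketone reduction with a bulky trialkylborohydride: hydride comes along the equatorial line from the β face to give the axial 3α-alcohol cis to the 2α-acetate, and the low temperature with an acidic quench prevents ester reduction and 2→3 acetyl migration (the acetate on the equatorial oxygen is in any case the more stable isomer).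

## Compound list

1 | (−)-sclareol, (13R)-labd-14-ene-8α,13-diol | C=C[C@](C)(O)CC[C@H]1[C@](C)(O)CC[C@H]2C(C)(C)CCC[C@]12C | starting material
2 | (13R)-labdane-8α,13,14,15-tetrol (both C14 epimers) | OCC(O)[C@](C)(O)CC[C@H]1[C@](C)(O)CC[C@H]2C(C)(C)CCC[C@]12C | intermediate
3 | (13R)-8α,13-dihydroxy-15-norlabdan-14-al | O=C[C@](C)(O)CC[C@H]1[C@](C)(O)CC[C@H]2C(C)(C)CCC[C@]12C | intermediate
4 | 8α-hydroxy-14,15-dinorlabdan-13-one | CC(=O)CC[C@H]1[C@](C)(O)CC[C@H]2C(C)(C)CCC[C@]12C | intermediate
5 | trimethyl phosphonoacetate | COC(=O)CP(=O)(OC)OC | starting material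
6 | methyl (13E)-8α-hydroxylabd-13-en-15-oate | COC(=O)/C=C(\C)CC[C@H]1[C@](C)(O)CC[C@H]2C(C)(C)CCC[C@]12C | intermediate
7 | methyl (13S)-8α-hydroxylabdan-15-oate | COC(=O)C[C@@H](C)CC[C@H]1[C@](C)(O)CC[C@H]2C(C)(C)CCC[C@]12C | intermediate
8 | methyl (13S)-3β,8α-dihydroxylabdan-15-oate | COC(=O)C[C@@H](C)CC[C@H]1[C@](C)(O)CC[C@H]2C(C)(C)[C@@H](O)CC[C@]12C | intermediate
9 | methyl (13S)-8α-hydroxy-3-oxolabdan-15-oate | COC(=O)C[C@@H](C)CC[C@H]1[C@](C)(O)CC[C@H]2C(C)(C)C(=O)CC[C@]12C | intermediate
10 | methyl (13S)-3-oxolabd-7-en-15-oate | COC(=O)C[C@@H](C)CC[C@H]1C(C)=CC[C@H]2C(C)(C)C(=O)CC[C@]12C | intermediate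
11 | methyl (13S)-3-(trimethylsilyloxy)labda-2,7-dien-15-oate | COC(=O)C[C@@H](C)CC[C@H]1C(C)=CC[C@H]2C(C)(C)C(O[Si](C)(C)C)=CC[C@]12C | intermediate
12 | methyl (13S)-2α-acetoxy-3-oxolabd-7-en-15-oate | COC(=O)C[C@@H](C)CC[C@H]1C(C)=CC[C@H]2C(C)(C)C(=O)[C@H](OC(C)=O)C[C@]12C | intermediate
13 | methyl (13S)-2α-acetoxy-3α-hydroxylabd-7-en-15-oate | COC(=O)C[C@@H](C)CC[C@H]1C(C)=CC[C@H]2C(C)(C)[C@H](O)[C@H](OC(C)=O)C[C@]12C | target

## Step count and risks

Total steps: 8. Longest linear sequence: 8 (from sclareol).

Steps most likely to fail: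

1. Step 4, the proposed new step (the enzyme may not accept the ester or may hydroxylate elsewhere). The fallback sets out from 1 and comes back at 8, using only known chemistry. The hydroxylation is run on sclareol itself, the established substrate of this enzyme family, to give 3β-hydroxysclareol F1. The free 3β-OH is then carried through the chemistry of steps 1 to 3. OsO4/NaIO4/2,6-lutidine cleavage proceeds through (13R)-labdane-3β,8α,13,14,15-pentol F2 and (13R)-3β,8α,13-trihydroxy-15-norlabdan-14-al F3, neither isolated, to 3β,8α-dihydroxy-14,15-dinorlabdan-13-one F4. Olefination with 5 gives methyl (13E)-3β,8α-dihydroxylabd-13-en-15-oate F5, and the copper hydride reduction of step 3 then delivers 8. The length is unchanged.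

2. Step 6 (regiochemistry of the dehydration: Δ7 against Δ8(17) and Δ8). The fallback sets out from 9 and comes back at 10, and splits the problem into two controlled events. SOCl2/pyridine in CH2Cl2 at −78 °C gives the kinetic exocyclic alkene, methyl (13S)-3-oxolabd-8(17)-en-15-oate F6. Hydrogen-atom-transfer isomerisation then moves the double bond into the ring, using Co(salen)Cl (trivalent cobalt; salen = N,N′-bis(3,5-di-tert-butylsalicylidene)-1,2-cyclohexanediaminate) with catalytic PhSiH3 in benzene at rt. The C8 radical loses the accessible C7 hydrogen rather than the hindered C9 hydrogen, giving 10.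

3. Step 8 (acetate loss or 2→3 acetyl migration during the hydride reduction). The fallback sets out from 12 and comes back at 13, and gives up acetate integrity on purpose. Reduction with excess LiBH(s-Bu)3 (THF, −78 → −40 °C) followed by K2CO3/MeOH converges every acetate isomer onto methyl (13S)-2α,3α-dihydroxylabd-7-en-15-oate F7. Regioselective acetylation of the unhindered equatorial 2α-OH (Ac2O 1.1 equiv, pyridine, 0 °C, or vinyl acetate with immobilised Candida antarctica lipase B) then gives 13; the axial, neopentylic 3α-OH does not react.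

Further compounds
F1 | step 4 | 3β-hydroxysclareol, (13R)-labd-14-ene-3β,8α,13-triol | C=C[C@](C)(O)CC[C@H]1[C@](C)(O)CC[C@H]2C(C)(C)[C@@H](O)CC[C@]12C
F2 | step 4 | (13R)-labdane-3β,8α,13,14,15-pentol (both C14 epimers) | OCC(O)[C@](C)(O)CC[C@H]1[C@](C)(O)CC[C@H]2C(C)(C)[C@@H](O)CC[C@]12C
F3 | step 4 | (13R)-3β,8α,13-trihydroxy-15-norlabdan-14-al | O=C[C@](C)(O)CC[C@H]1[C@](C)(O)CC[C@H]2C(C)(C)[C@@H](O)CC[C@]12C
F4 | step 4 | 3β,8α-dihydroxy-14,15-dinorlabdan-13-one | CC(=O)CC[C@H]1[C@](C)(O)CC[C@H]2C(C)(C)[C@@H](O)CC[C@]12C
F5 | step 4 | methyl (13E)-3β,8α-dihydroxylabd-13-en-15-oate | COC(=O)/C=C(\C)CC[C@H]1[C@](C)(O)CC[C@H]2C(C)(C)[C@@H](O)CC[C@]12C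
F6 | step 6 | methyl (13S)-3-oxolabd-8(17)-en-15-oate | COC(=O)C[C@@H](C)CC[C@H]1C(=C)CC[C@H]2C(C)(C)C(=O)CC[C@]12C
F7 | step 8 | methyl (13S)-2α,3α-dihydroxylabd-7-en-15-oate | COC(=O)C[C@@H](C)CC[C@H]1C(C)=CC[C@H]2C(C)(C)[C@H](O)[C@H](O)C[C@]12C
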